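Compound numbers are those of the steps and of the compound list below.

## Analysis of the target

The target (36) is a flavonol, a 3-hydroxy-4H-chromen-4-one built from benzo ring A and pyranone ring C, whose C2 carries aryl ring B. Ring B is fused to a 2,2-dimethyl-2H-pyran (ring D), so the flavonol sits on C7 of a 2,2-dimethyl-2H-chromene, para to the ring carbon that bears the styrene-type alkene and meta to the ring carbon that bears the pyran oxygen. Ring A is a fully substituted phloroglucinol: oxygen on C5, C7 and C8a (the last is O1 of ring C), 3-methylbut-2-enyl (prenyl) groups on C6 and C8, and the C4 carbonyl on C4a. There is no stereocentre and no stereogenic double bond, so only constitution has to be controlled. The sensitive groups are the two prenyl groups, each ortho to a phenol and so prone to acid-induced closure to 2,2-dimethylchromans, the C3''=C4'' alkene of ring D and the electron-rich enol at C3, so hydrogenolysis, strong oxidants and strong acids are excluded late in the route. The hard part is ring A, where the two prenyl groups flank the C7 hydroxyl; electrophilic prenylation of a trihydroxybenzene gives this pattern poorly because O-alkylation, over-alkylation and geminal dialkylation compete. The strategy rests on the strict alternation of substituents around ring A (C4a acyl, C5 O, C6 prenyl, C7 O, C8 prenyl, C8a O), a pattern that a benzannulation writes exactly when a four-carbon unit supplies C7, C4a, C5 and C6 and a two-carbon ynol ether supplies C8 and C8a, each partner bringing one prenyl group.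

## Retrosynthetic reasoning

36 to 35. The last bond cut is the O–CH2 bond of an ethyl ether on the C5 oxygen. This ethyl group is inherited from 3 and is carried as a protecting group through the whole route. It is removed last because only in 35 does it lie peri to the C4 carbonyl, where a chelating Lewis acid with a nucleophilic counter-ion can single it out. The forward step must dealkylate without protonating the prenyl groups.

35 to 31. Ring C is opened at O1–C2, which leads to the 1,3-diketone 31 with C3 already oxygenated and the three remaining hydroxyls masked as methoxymethyl acetals. This is the natural place to cut because hemiketalization and dehydration of an ortho-hydroxyaryl 1,3-diketone is the most dependable chromone closure. The forward step has to unmask the C8a oxygen, close the ring and remove the other acetals in one acidic operation mild enough for the prenyl groups.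

31 to 22 and 29. The C2–C3 bond is cut, which separates the ring B/D fragment as an acid chloride from the ring A ketone. Cutting here keeps the route convergent. It also brings in C3 with its oxygen attached, so no late oxidation at C3 is needed in the presence of three electron-rich alkenes. The forward reaction is a C-acylation of a ketone enolate.

22 to 17 and 20. The C4–C4a bond is cut. In 17, C4a carries the only ring hydrogen and lies between two oxygen substituents, so directed ortho-metalation gives the aryl anion there without any regiochemical choice. This is preferred to a Friedel–Crafts or Hoesch acylation because those need acids that the prenyl groups would not survive. Amide 20 supplies C4 and C3 with the C3 oxygen protected.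

17 to 16 to 15. These are protecting-group changes only. The silyl ether left by the benzannulation cannot direct metalation, so it is exchanged, together with the free C7 hydroxyl, for two methoxymethyl ethers.

15 to 5 and 10 (key disconnection). Ring A is cut at C7–C8 and C4a–C8a, the two bonds that join the partners, and at C6–C7, the bond that closes the ring. Cyclobutenone 5 supplies C7 (its carbonyl), C4a, C5 (with the ethoxy group) and C6 (with a prenyl group). Siloxyalkyne 10 supplies C8 (with the second prenyl group) and C8a (with the silyloxy group). The gain is that all six substituent positions follow from the connectivity of two stable, separately made partners, and the three oxygens arrive differentiated (ethyl ether, free phenol, silyl ether). The forward reaction must give a single regiochemistry in the ketene–alkyne union and must not engage the prenyl alkenes.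

5 to 2 and 3; 10 to 7. Cyclobutenone 5 is the [2+2] adduct of prenylketene 4, made from acid chloride 2 (from acid 1), with ynol ether 3. Siloxyalkyne 10 comes from ester 7 (from acid 6) by one-carbon homologation to ynolate 9 and O-silylation. Both partners are reached in two steps, so the risk is concentrated in the benzannulation.

29 to 23; 20 to 18. Acid chloride 29 comes from acid 28 and bromide 26, and 26 from salicylaldehyde 23 by a one-flask addition–cyclization through 24 and 25, where the ortho hydroxyl and formyl groups of 23 fix the pyran position. Amide 20 comes from hydroxy ester 18 by way of 19.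

## Alternatives that were turned down

Alternative 1: All of ring C is added in one operation to a preformed, symmetric ring A, 2,4-bis(3-methylbut-2-en-1-yl)benzene-1,3,5-triol A2; the bonds made are C4–C4a and O1–C2.
- Forward key step: dioxinone A3 is heated and releases the α-alkoxy aroylketene A4. A4 acylates the only free ring carbon of A2, and one of the two equivalent flanking hydroxyls condenses with the aryl ketone. This should give the 3-O-methoxymethyl ether A1, one acetal cleavage from 36.
- For it: convergence is the highest possible, the symmetry of A2 removes every regiochemical question at this stage, no oxygen has to be differentiated or dealkylated, and C3 arrives oxygenated. On step count and longest linear sequence this plan is clearly stronger than the chosen one.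
- Against it: A2 is reached only by twofold C-prenylation of an unprotected polyphenol, the poorly selective reaction that makes ring A difficult, or by a protected detour that erodes the step advantage. Acylketenes normally acylate phenols on oxygen, so C-acylation would depend on the nucleophilicity of the ring carbon or on a later acyl shift. The thermolysis (above 100 °C) is applied to three free phenols ortho to prenyl groups, where chroman formation and oxidation are to be expected. A3 with its 5-alkoxy group is itself a multistep building block.
- Comparison: for its extra steps the chosen strategy gives a ring A whose pattern is fixed by connectivity, with no step depending on selective prenylation, and forms the C4–C4a bond under non-acidic conditions on fully protected material.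

Alternative 2: This plan cuts ring D, not ring A: the C4'–C4'' bond and the O–C(CH3)2 bond of the pyran are made in one condensation–electrocyclization.
- Forward key step: methyl 3,5-dioxocyclohexane-1-carboxylate A6 condenses at its C2 with 3-methylbut-2-enal A7, and oxa-6π closure of the resulting 1-oxatriene should give the tetrahydrochromenone A5.
- For it: the symmetry of A6 makes the annulation regiochemically unambiguous, A6 and A7 are cheap, and the reaction is a well-established formal [3+3] process that needs no organometallic reagent. In cost and simplicity it is at least the equal of steps 11 and 12.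
- Against it: A5 carries a ring oxygen that 36 lacks, so reduction, dehydration and dehydrogenation are needed before the acid corresponding to 28 is reached, the last of them with an oxidant in the presence of the chromene alkene. The regiochemical question that the union of A6 with A7 answers is already answered by the ortho hydroxyl and formyl groups of 23. The plan spends its key step on the easy half of the molecule and leaves the diprenylated ring A unsolved.
- Comparison: the chosen route reaches 26 in one step and places its strategic step where the structural difficulty lies.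

Alternative 3: Ring A is cut at C4a–C8a and unfolded into the open-chain triketo ester A9, with both prenyl groups already on the carbons between the carbonyl groups.
- Forward key step: a chelating alkoxide base such as Mg(OMe)2 generates the carbanion at C4a, which attacks the ester carbon C8a in a Claisen cyclization; enolization gives chalcone A8, which would then be cyclized oxidatively to the flavonol.
- For it: like the chosen route it builds ring A de novo with the prenyl groups in place. It needs no protecting group on ring A and ends in a symmetric ring, so in protecting-group economy it is the stronger plan.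
- Against it: A9 has four acidic sites, an enone and two tertiary carbons between carbonyls. Its assembly by iterated acylation is long, and the cyclization must win against aldol-type closures onto ketones, lactonization to pyranones, retro-Claisen cleavage and conjugate addition to the enone. A8 has hydroxyls on both ortho positions of the acyl group, where alkaline peroxide oxidation of chalcones tends to close through the other enone carbon to five-membered-ring products, and it exposes three free phenols next to prenyl groups to an oxidant.
- Comparison: the chosen route obtains the same de novo ring A by a pericyclic cascade whose regiochemistry follows from the connectivity of two stable partners, not from competition among enolates, and brings in C3 already oxygenated. It pays with protecting-group steps and a late ether cleavage.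

Key step: step 5

Assumption: compounds 1, 3 (as its hexane solution), 6, 18 and 23 and the Grignard reagent of step 11 are taken to be purchasable as such.

## Route

Step 1
Reactants: 1 5-methylhex-4-enoic acid
Product: 2 5-methylhex-4-enoyl chloride
Conditions: (COCl)2, DMF (cat.), CH2Cl2, 0 °C → rt
Reagents that add atoms: oxalyl chloride, O=C(Cl)C(=O)Cl
Why: Acid chloride formation through the catalytic chloroiminium species; gas evolution drives it, and the isolated trisubstituted alkene should be untouched under anhydrous conditions with the hydrogen chloride swept out.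

Step 2
Reactants: 2 5-methylhex-4-enoyl chloride; 3 ethoxyacetylene
Product: 5 3-ethoxy-4-(3-methylbut-2-en-1-yl)cyclobut-2-en-1-one (racemic), via prenylketene 4 (not isolated)
Conditions: Et3N, Et2O–hexane, rt, slow addition of 2 to excess 3
Reagents that add atoms: none
Why: Dehydrochlorination gives monoalkylketene 4, which is trapped in the ketene–ynol ether [2+2] cycloaddition; the ketene carbonyl carbon bonds to the unsubstituted, nucleophilic alkyne carbon, so the ethoxy group ends on C3 and the prenyl group on C4. The C4 stereocentre forms racemic and is erased in step 5; keeping the ketene dilute against excess 3 suppresses its dimerization.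

Step 3
Reactants: 6 4-methylpent-3-enoic acid
Product: 7 ethyl 4-methylpent-3-enoate
Conditions: EtI, K2CO3, DMF, rt
Reagents that add atoms: iodoethane, CCI
Why: SN2 alkylation of the carboxylate; it avoids the strong acid of a Fischer esterification, which would lactonize this β,γ-unsaturated acid, and the weak base should leave the double bond out of conjugation.

Step 4
Reactants: 7 ethyl 4-methylpent-3-enoate
Product: 10 triisopropyl[(5-methylhex-4-en-1-yn-1-yl)oxy]silane, via dibromo enolate 8 (not isolated), via lithium ynolate 9 (not isolated)
Conditions: CH2Br2, lithium 2,2,6,6-tetramethylpiperidide, THF, −78 °C; n-BuLi, −78 °C → rt; i-Pr3SiCl, −78 °C → rt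
Reagents that add atoms: dibromomethane, BrCBr; chlorotriisopropylsilane, CC(C)[Si](Cl)(C(C)C)C(C)C
Why: Kowalski ester homologation: dibromomethyllithium adds to the ester, the adduct collapses to enolate 8, and bromine–lithium exchange followed by 1,2-shift of the alkyl group with loss of bromide gives ynolate 9. The bulky silyl chloride silylates 9 on oxygen, not on carbon.

Step 5
Reactants: 5 3-ethoxy-4-(3-methylbut-2-en-1-yl)cyclobut-2-en-1-one; 10 triisopropyl[(5-methylhex-4-en-1-yn-1-yl)oxy]silane
Product: 15 5-ethoxy-2,6-bis(3-methylbut-2-en-1-yl)-3-[(triisopropylsilyl)oxy]phenol, via vinylketene 11 (not isolated), via vinylcyclobutenone 12 (not isolated), via dienylketene 13 (not isolated), via cyclohexadienone 14 (not isolated)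
Conditions: toluene (ca. 0.5 M), argon, sealed tube, 80 °C then 110 °C; 10 in slight excess
Reagents that add atoms: none
Why: Heating opens 5 by conrotatory 4π cleavage of its C1–C4 bond, the prenyl group turning outward, to give vinylketene 11. The ketene C=C of 11 adds [2+2] to the triple bond of 10, the carbonyl carbon bonding to the alkyne carbon remote from oxygen (future C7–C8) and the ketene α-carbon to the oxygen-bearing carbon (future C4a–C8a), which gives 12. 12 reopens reversibly (4π), and the isomer with the alkenyl group turned inward, 13, is drained by a thermal disrotatory 6π electrocyclization that forms C6–C7 and closes ring A as a six-membered carbocycle; tautomerization of 14 gives the phenol. The closest known reaction type is the Danheiser benzannulation of cyclobutenones with siloxyalkynes to resorcinol monosilyl ethers; here the vinylketene source is a 3-alkoxy-4-alkylcyclobutenone, whose opening may need the upper end of the temperature range. No stereocentre survives: the sp3 carbons of 5, 12 and 14 are racemic and are erased on aromatization, as is the alkene geometry of 11 and 13. The step needs a single regiochemistry in the [2+2] event, and the polarization of the siloxyalkyne (nucleophilic at the carbon remote from oxygen) secures it, so the ring carries O, prenyl, O, prenyl, O, H in the order of the target. It also needs the ketene to prefer the ynol ether over the two trisubstituted alkenes; these are far less nucleophilic, and the outward-turned prenyl group of 11 cannot reach its own ketene. The hydroxyl of 15 is flanked by two prenyl groups, which should protect it from acylation by unreacted ketene.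

Step 6
Reactants: 15 5-ethoxy-2,6-bis(3-methylbut-2-en-1-yl)-3-[(triisopropylsilyl)oxy]phenol
Product: 16 5-ethoxy-2,4-bis(3-methylbut-2-en-1-yl)benzene-1,3-diol
Conditions: Bu4NF, AcOH, THF, 0 °C
Reagents that add atoms: none
Why: Fluoride cleavage of the aryl silyl ether; the acetic acid buffer keeps the electron-rich resorcinol out of its air-sensitive phenoxide form, and the prenyl groups and the ethyl ether are inert.

Step 7
Reactants: 16 5-ethoxy-2,4-bis(3-methylbut-2-en-1-yl)benzene-1,3-diol
Product: 17 1-ethoxy-3,5-bis(methoxymethoxy)-2,4-bis(3-methylbut-2-en-1-yl)benzene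
Conditions: NaH, MeOCH2Cl, DMF, 0 °C → rt
Reagents that add atoms: chloromethyl methyl ether, COCCl
Why: Williamson-type O-alkylation of both phenoxides, including the hindered one between the prenyl groups. Methoxymethyl ethers are chosen because they are strong oxygen-based directing groups for the metalation that follows and can be removed together at the end.

Step 8
Reactants: 18 ethyl glycolate
Product: 19 ethyl 2-(methoxymethoxy)acetate
Conditions: MeOCH2Cl, i-Pr2NEt, CH2Cl2, 0 °C → rt
Reagents that add atoms: chloromethyl methyl ether, COCCl
Why: Standard acetal protection of a primary alcohol with the α-chloro ether under amine base.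

Step 9
Reactants: 19 ethyl 2-(methoxymethoxy)acetate
Product: 20 N-methoxy-2-(methoxymethoxy)-N-methylacetamide
Conditions: MeNH(OMe)·HCl, i-PrMgCl, THF, −20 °C
Reagents that add atoms: N,O-dimethylhydroxylamine hydrochloride, CNOC.Cl
Why: Weinreb amidation of the ester by the magnesium amide generated in the flask; the ester is not enolized appreciably at this temperature.

Step 10
Reactants: 17 1-ethoxy-3,5-bis(methoxymethoxy)-2,4-bis(3-methylbut-2-en-1-yl)benzene; 20 N-methoxy-2-(methoxymethoxy)-N-methylacetamide
Product: 22 1-[2-ethoxy-4,6-bis(methoxymethoxy)-3,5-bis(3-methylbut-2-en-1-yl)phenyl]-2-(methoxymethoxy)ethan-1-one, via aryllithium 21 (not isolated)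
Conditions: n-BuLi, TMEDA, THF, 0 °C; then 20, −78 → 0 °C
Reagents that add atoms: none
Why: Directed ortho-metalation at the only ring hydrogen, which lies between the acetal and the ethoxy oxygen, gives 21. Its addition to the Weinreb amide stops at the chelated tetrahedral adduct and releases the ketone on work-up, so C4–C4a is formed without any Lewis acid.

Step 11
Reactants: 23 4-bromo-2-hydroxybenzaldehyde
Product: 26 7-bromo-2,2-dimethyl-2H-chromene, via benzylic alcohol 24 (not isolated), via quinone methide 25 (not isolated)
Conditions: Me2C=CHMgBr (2.3 equiv), THF, 0 °C → rt; aq. NH4Cl; then pyridinium p-toluenesulfonate (cat.), toluene, 70 °C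
Reagents that add atoms: (2-methylprop-1-en-1-yl)magnesium bromide, CC(C)=C[Mg]Br
Why: Grignard addition to the aldehyde (one equivalent is spent on the phenol) gives the benzylic, allylic alcohol 24 as a racemate. Mild acid dehydrates it to ortho-quinone methide 25, which closes by oxa-6π electrocyclization onto the dimethyl-substituted terminus. The ortho hydroxyl and formyl groups of 23 fix the position of the pyran, so only the 7-bromo isomer can form.

Step 12
Reactants: 26 7-bromo-2,2-dimethyl-2H-chromene
Product: 28 2,2-dimethyl-2H-chromene-7-carboxylic acid, via aryllithium 27 (not isolated)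
Conditions: n-BuLi, THF, −78 °C; CO2; cold dilute aq. HCl
Reagents that add atoms: carbon dioxide, O=C=O
Why: Bromine–lithium exchange at low temperature and carboxylation of 27; the chromene alkene does not react with the alkyllithium at −78 °C.

Step 13
Reactants: 28 2,2-dimethyl-2H-chromene-7-carboxylic acid
Product: 29 2,2-dimethyl-2H-chromene-7-carbonyl chloride
Conditions: (COCl)2, DMF (cat.), CH2Cl2, 0 °C → rt
Reagents that add atoms: oxalyl chloride, O=C(Cl)C(=O)Cl
Why: Acid chloride formation as in step 1; the chromene alkene, deactivated by the para acyl group, should tolerate the brief exposure to hydrogen chloride.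

Step 14
Reactants: 22 1-[2-ethoxy-4,6-bis(methoxymethoxy)-3,5-bis(3-methylbut-2-en-1-yl)phenyl]-2-(methoxymethoxy)ethan-1-one; 29 2,2-dimethyl-2H-chromene-7-carbonyl chloride
Product: 31 1-(2,2-dimethyl-2H-chromen-7-yl)-3-[2-ethoxy-4,6-bis(methoxymethoxy)-3,5-bis(3-methylbut-2-en-1-yl)phenyl]-2-(methoxymethoxy)propane-1,3-dione (racemic; keto–enol mixture), via lithium enolate 30 (not isolated)
Conditions: LiN(SiMe3)2 (2.2 equiv), THF, −78 °C; then 29, −78 → −20 °C
Reagents that add atoms: none
Why: Claisen-type C-acylation of the chelated lithium enolate 30 by the aroyl chloride forms C2–C3. The second equivalent of base deprotonates the more acidic 1,3-diketone as it forms, which protects it from a second acylation; the new stereocentre is racemic and is lost in step 15.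

Step 15
Reactants: 31 1-(2,2-dimethyl-2H-chromen-7-yl)-3-[2-ethoxy-4,6-bis(methoxymethoxy)-3,5-bis(3-methylbut-2-en-1-yl)phenyl]-2-(methoxymethoxy)propane-1,3-dione
Product: 35 2-(2,2-dimethyl-2H-chromen-7-yl)-5-ethoxy-3,7-dihydroxy-6,8-bis(3-methylbut-2-en-1-yl)-4H-chromen-4-one, via dihydroxy diketone 32 (not isolated), via hemiketal 33 (not isolated), via acetal-protected flavone 34 (not isolated)
Conditions: HCl (ca. 2 M), MeOH–THF, 45 °C, stopped at full conversion
Reagents that add atoms: none
Why: Acid-catalysed acetal exchange with methanol unmasks the phenols (32), the C8a hydroxyl adds to the aroyl carbonyl (6-exo-trig hemiketalization to 33), loss of water gives ring C (34), and the enol acetal at C3 is expected to go last. Only the C8a oxygen can close the ring because C5 still carries its ethyl group. Acid strength and temperature are kept moderate so that cyclodehydration outruns protonation of the prenyl and chromene alkenes.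

Step 16
Reactants: 35 2-(2,2-dimethyl-2H-chromen-7-yl)-5-ethoxy-3,7-dihydroxy-6,8-bis(3-methylbut-2-en-1-yl)-4H-chromen-4-one
Product: 36 2-(2,2-dimethyl-2H-chromen-7-yl)-3,5,7-trihydroxy-6,8-bis(3-methylbut-2-en-1-yl)-4H-chromen-4-one
Conditions: MgI2·OEt2 (excess), THF, reflux
Reagents that add atoms: none
Why: Chelation-assisted ether cleavage: magnesium binds the C4 carbonyl and the C5 ether oxygen in a six-membered chelate, and iodide removes the ethyl group by SN2. Magnesium halide etherates are used for this kind of carbonyl-directed dealkylation of aryl ethers and are mild toward prenyl groups and free phenols; the ethyl group is expected to react more slowly than a methyl group.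

## Compound list

1 | 5-methylhex-4-enoic acid | CC(C)=CCCC(=O)O | starting material
2 | 5-methylhex-4-enoyl chloride | CC(C)=CCCC(=O)Cl | intermediate
3 | ethoxyacetylene | CCOC#C | starting material
4 | 5-methylhexa-1,4-dien-1-one (prenylketene) | O=C=CCC=C(C)C | intermediate (not isolated)
5 | 3-ethoxy-4-(3-methylbut-2-en-1-yl)cyclobut-2-en-1-one (racemic) | CCOC1=CC(=O)C1CC=C(C)C | intermediate
6 | 4-methylpent-3-enoic acid | CC(C)=CCC(=O)O | starting material
7 | ethyl 4-methylpent-3-enoate | CCOC(=O)CC=C(C)C | intermediate
8 | lithium 1,1-dibromo-5-methylhexa-1,4-dien-2-olate | [Li+].[O-]C(CC=C(C)C)=C(Br)Br | intermediate (not isolated)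
9 | lithium 5-methylhex-4-en-1-yn-1-olate | [Li+].[O-]C#CCC=C(C)C | intermediate (not isolated)
10 | triisopropyl[(5-methylhex-4-en-1-yn-1-yl)oxy]silane | CC(C)=CCC#CO[Si](C(C)C)(C(C)C)C(C)C | intermediate
11 | (3Z)-3-ethoxy-7-methylocta-1,3,6-trien-1-one | O=C=C/C(OCC)=C/CC=C(C)C | intermediate (not isolated)
12 | 4-[(1Z)-1-ethoxy-5-methylhexa-1,4-dien-1-yl]-2-(3-methylbut-2-en-1-yl)-3-[(triisopropylsilyl)oxy]cyclobut-2-en-1-one (racemic) | O=C1C(CC=C(C)C)=C(O[Si](C(C)C)(C(C)C)C(C)C)C1/C(OCC)=C/CC=C(C)C | intermediate (not isolated)
13 | (3E,5Z)-5-ethoxy-9-methyl-2-(3-methylbut-2-en-1-yl)-3-[(triisopropylsilyl)oxy]deca-1,3,5,8-tetraen-1-one | O=C=C(CC=C(C)C)/C(O[Si](C(C)C)(C(C)C)C(C)C)=C\C(OCC)=C\CC=C(C)C | intermediate (not isolated)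
14 | 5-ethoxy-2,6-bis(3-methylbut-2-en-1-yl)-3-[(triisopropylsilyl)oxy]cyclohexa-2,4-dien-1-one (racemic) | O=C1C(CC=C(C)C)=C(O[Si](C(C)C)(C(C)C)C(C)C)C=C(OCC)C1CC=C(C)C | intermediate (not isolated)
15 | 5-ethoxy-2,6-bis(3-methylbut-2-en-1-yl)-3-[(triisopropylsilyl)oxy]phenol | CCOc1cc(O[Si](C(C)C)(C(C)C)C(C)C)c(CC=C(C)C)c(O)c1CC=C(C)C | intermediate
16 | 5-ethoxy-2,4-bis(3-methylbut-2-en-1-yl)benzene-1,3-diol | CCOc1cc(O)c(CC=C(C)C)c(O)c1CC=C(C)C | intermediate
17 | 1-ethoxy-3,5-bis(methoxymethoxy)-2,4-bis(3-methylbut-2-en-1-yl)benzene | CCOc1cc(OCOC)c(CC=C(C)C)c(OCOC)c1CC=C(C)C | intermediate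
18 | ethyl glycolate | CCOC(=O)CO | starting material
19 | ethyl 2-(methoxymethoxy)acetate | CCOC(=O)COCOC | intermediate
20 | N-methoxy-2-(methoxymethoxy)-N-methylacetamide | COCOCC(=O)N(C)OC | intermediate
21 | [2-ethoxy-4,6-bis(methoxymethoxy)-3,5-bis(3-methylbut-2-en-1-yl)phenyl]lithium | [Li]c1c(OCC)c(CC=C(C)C)c(OCOC)c(CC=C(C)C)c1OCOC | intermediate (not isolated)
22 | 1-[2-ethoxy-4,6-bis(methoxymethoxy)-3,5-bis(3-methylbut-2-en-1-yl)phenyl]-2-(methoxymethoxy)ethan-1-one | CCOc1c(C(=O)COCOC)c(OCOC)c(CC=C(C)C)c(OCOC)c1CC=C(C)C | intermediate
23 | 4-bromo-2-hydroxybenzaldehyde | O=Cc1ccc(Br)cc1O | starting material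
24 | 5-bromo-2-(1-hydroxy-3-methylbut-2-en-1-yl)phenol (racemic) | CC(C)=CC(O)c1ccc(Br)cc1O | intermediate (not isolated)
25 | 3-bromo-6-(3-methylbut-2-en-1-ylidene)cyclohexa-2,4-dien-1-one (exocyclic alkene geometry not defined) | CC(C)=CC=C1C=CC(Br)=CC1=O | intermediate (not isolated)
26 | 7-bromo-2,2-dimethyl-2H-chromene | CC1(C)C=Cc2ccc(Br)cc2O1 | intermediate
27 | (2,2-dimethyl-2H-chromen-7-yl)lithium | [Li]c1ccc2C=CC(C)(C)Oc2c1 | intermediate (not isolated)
28 | 2,2-dimethyl-2H-chromene-7-carboxylic acid | CC1(C)C=Cc2ccc(C(=O)O)cc2O1 | intermediate
29 | 2,2-dimethyl-2H-chromene-7-carbonyl chloride | CC1(C)C=Cc2ccc(C(=O)Cl)cc2O1 | intermediate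
30 | lithium (Z)-1-[2-ethoxy-4,6-bis(methoxymethoxy)-3,5-bis(3-methylbut-2-en-1-yl)phenyl]-2-(methoxymethoxy)ethen-1-olate | [Li+].[O-]/C(=C\OCOC)c1c(OCC)c(CC=C(C)C)c(OCOC)c(CC=C(C)C)c1OCOC | intermediate (not isolated)
31 | 1-(2,2-dimethyl-2H-chromen-7-yl)-3-[2-ethoxy-4,6-bis(methoxymethoxy)-3,5-bis(3-methylbut-2-en-1-yl)phenyl]-2-(methoxymethoxy)propane-1,3-dione (racemic) | CCOc1c(C(=O)C(OCOC)C(=O)c2ccc3C=CC(C)(C)Oc3c2)c(OCOC)c(CC=C(C)C)c(OCOC)c1CC=C(C)C | intermediate
32 | 1-(2,2-dimethyl-2H-chromen-7-yl)-3-[2-ethoxy-4,6-dihydroxy-3,5-bis(3-methylbut-2-en-1-yl)phenyl]-2-(methoxymethoxy)propane-1,3-dione (racemic) | CCOc1c(C(=O)C(OCOC)C(=O)c2ccc3C=CC(C)(C)Oc3c2)c(O)c(CC=C(C)C)c(O)c1CC=C(C)C | intermediate (not isolated)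
33 | 2-(2,2-dimethyl-2H-chromen-7-yl)-5-ethoxy-2,7-dihydroxy-3-(methoxymethoxy)-6,8-bis(3-methylbut-2-en-1-yl)-2,3-dihydro-4H-chromen-4-one (mixture of diastereomers, racemic) | CCOc1c(CC=C(C)C)c(O)c(CC=C(C)C)c2OC(O)(c3ccc4C=CC(C)(C)Oc4c3)C(OCOC)C(=O)c12 | intermediate (not isolated)
34 | 2-(2,2-dimethyl-2H-chromen-7-yl)-5-ethoxy-7-hydroxy-3-(methoxymethoxy)-6,8-bis(3-methylbut-2-en-1-yl)-4H-chromen-4-one | CCOc1c(CC=C(C)C)c(O)c(CC=C(C)C)c2oc(-c3ccc4C=CC(C)(C)Oc4c3)c(OCOC)c(=O)c12 | intermediate (not isolated)
35 | 2-(2,2-dimethyl-2H-chromen-7-yl)-5-ethoxy-3,7-dihydroxy-6,8-bis(3-methylbut-2-en-1-yl)-4H-chromen-4-one | CCOc1c(CC=C(C)C)c(O)c(CC=C(C)C)c2oc(-c3ccc4C=CC(C)(C)Oc4c3)c(O)c(=O)c12 | intermediate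
36 | 2-(2,2-dimethyl-2H-chromen-7-yl)-3,5,7-trihydroxy-6,8-bis(3-methylbut-2-en-1-yl)-4H-chromen-4-one | CC(C)=CCc1c(O)c(CC=C(C)C)c2oc(-c3ccc4c(c3)OC(C)(C)C=C4)c(O)c(=O)c2c1O | target

## Step count and the least certain steps

Total: 16 steps. Longest linear sequence: 9 steps (steps 1, 2, 5, 6, 7, 10, 14, 15, 16; the branch through steps 3 and 4 is equally long).

Step 5 (key step). The opening of 5 is slowed by its vinylogous-ester stabilization. The temperature then needed may approach that at which 10 isomerizes by silyl shift and the ketenes oligomerize, so the union could stall or lose material. Fallback (sets out from 7 and 10, returns at 15): vinylketene 11 is generated at room temperature by photochemical Wolff rearrangement, the second-generation Danheiser benzannulation. Ester 7 is reduced with i-Bu2AlH at −78 °C to 4-methylpent-3-enal F1. A Horner–Wadsworth–Emmons reaction of F1 with triethyl 2-ethoxy-2-phosphonoacetate (NaH, THF) gives ethyl 2-ethoxy-6-methylhepta-2,5-dienoate F2. Saponification with LiOH gives 2-ethoxy-6-methylhepta-2,5-dienoic acid F3, oxalyl chloride gives 2-ethoxy-6-methylhepta-2,5-dienoyl chloride F4, and diazomethane gives 1-diazo-3-ethoxy-7-methylocta-3,6-dien-2-one F5. Irradiation of F5 with 10 in 1,2-dichloroethane should form 11 by migration of the alkenyl group, and the sequence then runs through 12, 13 and 14 to 15, with brief warming to complete the last two pericyclic steps. Both alkene isomers of F5 converge on 15 because that geometry disappears on aromatization.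

Step 4. The α-hydrogens of 7 are allylic as well as α to the ester, so deprotonation by the carbenoid or by the amide base may compete with carbonyl addition and return conjugated or recovered ester. Fallback (sets out from 1, returns at 10 through 9): the ynolate is made by double bromine–lithium exchange on an α,α-dibromo ester. Acid 1 is esterified (EtI, K2CO3) to ethyl 5-methylhex-4-enoate F6. Two rounds of enolate bromination (LiN(i-Pr)2, then 1,2-dibromotetrachloroethane) lead through ethyl 2-bromo-5-methylhex-4-enoate F7 to ethyl 2,2-dibromo-5-methylhex-4-enoate F8. Treatment of F8 with t-BuLi (4 equiv, THF, −78 → 0 °C) should give ynolate 9 with loss of ethoxide, and silylation as in step 4 gives 10.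

Step 14. The enolate 30 is trisubstituted and flanked by a di-ortho-substituted aryl group, so O-acylation to the enol ester may compete with C-acylation. Fallback (sets out from 22 and 26, returns at 31): the C2–C3 bond is made by an aldol addition, which can only occur at carbon, followed by oxidation. Bromide 26 is converted through 27 (n-BuLi, then DMF) into 2,2-dimethyl-2H-chromene-7-carbaldehyde F9. The enolate 30 (from 22 and one equivalent of LiN(SiMe3)2) adds to F9 to give 3-(2,2-dimethyl-2H-chromen-7-yl)-1-[2-ethoxy-4,6-bis(methoxymethoxy)-3,5-bis(3-methylbut-2-en-1-yl)phenyl]-3-hydroxy-2-(methoxymethoxy)propan-1-one F10. Dess–Martin periodinane oxidizes F10 to 31.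

Step 15. Protonation of a prenyl alkene next to a freshly unmasked phenol, followed by closure to a dimethylchroman, or addition of methanol to the chromene alkene, may compete with acetal cleavage and cyclodehydration. Fallback (sets out from 31, returns at 35): unmasking and ring closure are separated, and the Brønsted acid is replaced by a buffered silyl triflate. Me3SiOTf with 2,2'-bipyridyl (CH2Cl2, 0 °C) converts the three acetals into silyl ethers and N-alkylpyridinium salts, which water hydrolyses to 1-(2,2-dimethyl-2H-chromen-7-yl)-3-[2-ethoxy-4,6-dihydroxy-3,5-bis(3-methylbut-2-en-1-yl)phenyl]-2-hydroxypropane-1,3-dione F11 (in equilibrium with its cyclic hemiketal). F11 is then dehydrated to 35 in buffered acetic acid (AcOH, NaOAc, 60 °C).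

Step 16. Iodide attack on an ethyl group is slower than on the methyl group for which this reagent is established, so the long heating with the Lewis acid may give incomplete conversion or acid-promoted cyclization of a prenyl group onto a neighbouring phenol. Fallback (sets out from 22, returns at 36): the ether is cleaved earlier with a thiolate on a substrate without free phenols, and the liberated hydroxyl is used for ring closure. This is permissible because ring A becomes symmetric once both oxygens flanking C4a are free. NaSEt in DMF at 110 °C dealkylates the ethoxy group ortho to the ketone of 22 and gives 1-[2-hydroxy-4,6-bis(methoxymethoxy)-3,5-bis(3-methylbut-2-en-1-yl)phenyl]-2-(methoxymethoxy)ethan-1-one F12. Its dianion (LiN(SiMe3)2, 3.3 equiv) is C-acylated with 29 to give 1-(2,2-dimethyl-2H-chromen-7-yl)-3-[2-hydroxy-4,6-bis(methoxymethoxy)-3,5-bis(3-methylbut-2-en-1-yl)phenyl]-2-(methoxymethoxy)propane-1,3-dione F13. The conditions of step 15 then close ring C and remove the three acetals to give 36 directly.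

## Further compounds

F1 | step 5 | 4-methylpent-3-enal | CC(C)=CCC=O
F2 | step 5 | ethyl 2-ethoxy-6-methylhepta-2,5-dienoate (mixture of C2 alkene isomers) | CCOC(=O)C(OCC)=CCC=C(C)C
F3 | step 5 | 2-ethoxy-6-methylhepta-2,5-dienoic acid (mixture of C2 alkene isomers) | CCOC(=CCC=C(C)C)C(=O)O
F4 | step 5 | 2-ethoxy-6-methylhepta-2,5-dienoyl chloride (mixture of C2 alkene isomers) | CCOC(=CCC=C(C)C)C(=O)Cl
F5 | step 5 | 1-diazo-3-ethoxy-7-methylocta-3,6-dien-2-one (mixture of C3 alkene isomers) | CCOC(=CCC=C(C)C)C(=O)C=[N+]=[N-]
F6 | step 4 | ethyl 5-methylhex-4-enoate | CCOC(=O)CCC=C(C)C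
F7 | step 4 | ethyl 2-bromo-5-methylhex-4-enoate (racemic) | CCOC(=O)C(Br)CC=C(C)C
F8 | step 4 | ethyl 2,2-dibromo-5-methylhex-4-enoate | CCOC(=O)C(Br)(Br)CC=C(C)C
F9 | step 14 | 2,2-dimethyl-2H-chromene-7-carbaldehyde | CC1(C)C=Cc2ccc(C=O)cc2O1
F10 | step 14 | 3-(2,2-dimethyl-2H-chromen-7-yl)-1-[2-ethoxy-4,6-bis(methoxymethoxy)-3,5-bis(3-methylbut-2-en-1-yl)phenyl]-3-hydroxy-2-(methoxymethoxy)propan-1-one (mixture of diastereomers, racemic) | CCOc1c(C(=O)C(OCOC)C(O)c2ccc3C=CC(C)(C)Oc3c2)c(OCOC)c(CC=C(C)C)c(OCOC)c1CC=C(C)C
F11 | step 15 | 1-(2,2-dimethyl-2H-chromen-7-yl)-3-[2-ethoxy-4,6-dihydroxy-3,5-bis(3-methylbut-2-en-1-yl)phenyl]-2-hydroxypropane-1,3-dione (racemic) | CCOc1c(C(=O)C(O)C(=O)c2ccc3C=CC(C)(C)Oc3c2)c(O)c(CC=C(C)C)c(O)c1CC=C(C)C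
F12 | step 16 | 1-[2-hydroxy-4,6-bis(methoxymethoxy)-3,5-bis(3-methylbut-2-en-1-yl)phenyl]-2-(methoxymethoxy)ethan-1-one | COCOCC(=O)c1c(O)c(CC=C(C)C)c(OCOC)c(CC=C(C)C)c1OCOC
F13 | step 16 | 1-(2,2-dimethyl-2H-chromen-7-yl)-3-[2-hydroxy-4,6-bis(methoxymethoxy)-3,5-bis(3-methylbut-2-en-1-yl)phenyl]-2-(methoxymethoxy)propane-1,3-dione (racemic) | COCOC(C(=O)c1ccc2C=CC(C)(C)Oc2c1)C(=O)c1c(O)c(CC=C(C)C)c(OCOC)c(CC=C(C)C)c1OCOC
A1 | alternative 1 | 2-(2,2-dimethyl-2H-chromen-7-yl)-5,7-dihydroxy-3-(methoxymethoxy)-6,8-bis(3-methylbut-2-en-1-yl)-4H-chromen-4-one | CC(C)=CCc1c(O)c(CC=C(C)C)c2oc(-c3ccc4c(c3)OC(C)(C)C=C4)c(OCOC)c(=O)c2c1O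
A2 | alternative 1 | 2,4-bis(3-methylbut-2-en-1-yl)benzene-1,3,5-triol | CC(C)=CCc1c(O)cc(O)c(CC=C(C)C)c1O
A3 | alternative 1 | 6-(2,2-dimethyl-2H-chromen-7-yl)-5-(methoxymethoxy)-2,2-dimethyl-4H-1,3-dioxin-4-one | COCOC1=C(c2ccc3C=CC(C)(C)Oc3c2)OC(C)(C)OC1=O
A4 | alternative 1 | 3-(2,2-dimethyl-2H-chromen-7-yl)-2-(methoxymethoxy)prop-1-ene-1,3-dione | COCOC(=C=O)C(=O)c1ccc2C=CC(C)(C)Oc2c1
A5 | alternative 2 | methyl 2,2-dimethyl-5-oxo-5,6,7,8-tetrahydro-2H-chromene-7-carboxylate (racemic) | COC(=O)C1CC(=O)C2=C(C1)OC(C)(C)C=C2
A6 | alternative 2 | methyl 3,5-dioxocyclohexane-1-carboxylate | COC(=O)C1CC(=O)CC(=O)C1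
A7 | alternative 2 | 3-methylbut-2-enal | CC(C)=CC=O
A8 | alternative 3 | (E)-3-(2,2-dimethyl-2H-chromen-7-yl)-1-[2,4,6-trihydroxy-3,5-bis(3-methylbut-2-en-1-yl)phenyl]prop-2-en-1-one | CC(C)=CCc1c(O)c(CC=C(C)C)c(O)c(C(=O)/C=C/c2ccc3C=CC(C)(C)Oc3c2)c1O
A9 | alternative 3 | methyl (E)-9-(2,2-dimethyl-2H-chromen-7-yl)-2,4-bis(3-methylbut-2-en-1-yl)-3,5,7-trioxonon-8-enoate (mixture of diastereomers, racemic) | COC(=O)C(CC=C(C)C)C(=O)C(CC=C(C)C)C(=O)CC(=O)/C=C/c1ccc2C=CC(C)(C)Oc2c1
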